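The hour is the wrong clock for these four set-ups, in which D, kept at balance with its dimer D2, reacts with Q to give D.Q, and D.Q turns reversibly into G.

| flask | D | Q | remark | time |
|---|---|---|---|---|
| amber | 0.24 M | 0.500 equiv | one stirred flow tank at steady state, fed with the mixture as stated, mean residence time 4.0 h |  |
| violet | 0.24 M | 0.500 equiv (fed, over 3.20 h) | all but Q at the start; Q goes in evenly over 3.20 h, the run ends at 4.0 h | 4.0 h |
| ochre | 0.24 M (fed, over 3.20 h) | 0.500 equiv | a stirred flask in which D is dosed at a steady rate over 3.20 h without added volume, worked up at 4.0 h | 4.0 h |
| grey | 0.24 M | 0.500 equiv | a closed flask charged with all of it at once and left for 4.0 h | 4.0 h |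

* the set-up with the highest share of D.Q in all that became D.Q or G, at the outlet or at the end ("none" if the first two lie within 2 percentage points) (amber / violet / ochre / grey / none)
* share of D.Q in all that became D.Q or G, at the outlet or at the end, amber
* share of D.Q in all that became D.Q or G, at the outlet or at the end, violet
* share of D.Q in all that became D.Q or G, at the outlet or at the end, ochre
* share of D.Q in all that became D.Q or G, at the outlet or at the end, grey

- a species is counted by the D in it: one D2 or L counts as two
- for a step with 2 of a species take k times the square, and two of it per event
- the stated concentrations are those of everything mixed, before any reaction; amounts are the same in each set-up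
- the feed brings no volume worth counting
- run time (violet): 4.0 h

Two chemists dispute this share. The first holds that D.Q and G simply stand at balance, where G/D.Q is 0.36, so every set-up gives the same share, f = 73.5 %. Her argument is the settling time T of the pair (its relaxation time), one over the sum of forward and back constants: from a forward constant of 0.00945 /min, T is 28.0 min, shorter than a run of 240 min.

The second answers that D.Q is still being made at the end, and G trails it. I side with the second. While making goes on, D.Q stands above balance by g × rate × T, where g = 26.5 % is the share of G at balance. Dividing by the total made gives share = f + gT/M, where the making time M is the total made divided by the rate at the end.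

The fast balance leaves free D at the root of total D over twice its constant, 0.00220 M at full charge. At that level a run uses 11.2 % of Q, so I take the rate as steady once feeding stops.

Grey has M = 240 min, giving 76.6 %. In amber the tank balance gives M = 240 min + T, so 76.3 %. In violet Q climbs evenly, so M loses half of the 192 min of dosing: 144 min, giving 78.7 %. In ochre free D climbs as the root of time, so M loses a third of the dosing time: 176 min, giving 77.7 %. Violet leads ochre by 0.94 percentage points, less than the margin of 2 points.

The forecast stands on the second side: 76.3 % for amber, 78.5 % for violet, 77.6 % for ochre, 76.5 % for grey, best none. Its ground: “Fresh D.Q therefore lifts the share slightly above that.” My reckoning differs slightly from it: mine stands 0.18 points above its violet, 0.14 points above its ochre and 0.12 points above its grey.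

The simulation gives 76.3 % for amber, 78.4 % for violet, 77.6 % for ochre and 76.5 % for grey, and best is none. Every share lies above the first chemist's f.

    D.Q ⇌ G (K1 = 0.36, k1 = 0.00945 /min)
    2 D → L (k2 = 6.29 × 10⁻⁵ /M/min)
    D + Q → D.Q (k3 = 0.212 /M/min)
    2 D ⇌ D2, settled at all times (K4 = 24900 /M)

The main reason amber stands at 76.3 % is the way back from G to D.Q: with that reverse step struck out, amber falls to 30.6 %. With that way back in place T is 28.0 min, and amber's residence time is 8.57 settling times. Violet, left until 40.0 h, has had 85.7 settling times, and there the first chemist is right: it reads 73.7 %, close to her 73.5 %.

All constants are those of an exercise; what happens was integrated by code.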